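In Friday's flask the coupling partner comes in at 0.00707 M min⁻¹, while at the start the starting material goes to homo dimer at 0.00512 M min⁻¹, and my reckoning rests on these two rates.

    starting material + coupling partner + catalyst → catalyst + target (k1 = 18200 L² mol⁻² min⁻¹)
    second substrate + coupling partner + catalyst → catalyst + second product (k2 = 200 L² mol⁻² min⁻¹)
    catalyst + added ligand ⇌ idle complex (K3 = 5150 L mol⁻¹, k3 = 587 L mol⁻¹ min⁻¹)
    2 starting material → homo dimer (k4 = 0.278 L mol⁻¹ min⁻¹)

| flask | starting material | coupling partner | second substrate | catalyst | added ligand | time | remark |
|---|---|---|---|---|---|---|---|
| Sunday's | 0.096 M (fed, over 15 min) | 0.106 M | 0.192 M | 1.2 mM | 0.89 mM | 40 min | all else is in the flask from the start; the feed brings no volume worth counting |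
| Tuesday's | 0.096 M | 0.106 M (in portions, 5, over 15 min) | 0.192 M | 1.2 mM | 0.89 mM | 40 min | first portion at the start, last at 15 min |
| Monday's | 0.096 M | 0.106 M | 0.192 M | 1.2 mM | 0.89 mM | 40 min | everything together at the start |
| Friday's | 0.096 M | 0.106 M (fed, over 15 min) | 0.192 M | 1.2 mM | 0.89 mM | 40 min | all else is in the flask from the start; the feed brings no volume worth counting |

* the best flask by amount of target, in percent of the starting material charged; "all alike" if 1.5 percentage points covers them all (Sunday's / Tuesday's / Monday's / Friday's / all alike)
* amount of target at the end, in percent of the starting material charged, Sunday's
* amount of target at the end, in percent of the starting material charged, Tuesday's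
* amount of target at the end, in percent of the starting material charged, Monday's
* amount of target at the end, in percent of the starting material charged, Friday's

- percent here means starting material units held: one homo dimer counts as two
- a step written with two of one species runs at k times the square of its concentration and takes two of it each time
- run time (Sunday's): 40 min

I take these two rates for Friday's flask because the dosing time is 32 times the partner's lifetime against everything charged, so while starting material stands, I let the partner react as it comes. At the charges, the second substrate's claim on the partner is hardly any of the starting material's.

Then c(starting material) falls in a straight line and reaches zero after 13.6 min, a little sooner than the feed ends. The dimer rate goes with the square of c(starting material), so along that line it adds up to a third of its starting value times that emptying time. As a share of the charge, that is the dimer rate at the start over 3 times the feed rate, 24.2 %. This share is the starving loss, the selectivity loss of the dosing, and it leaves me 75.8 % of target in Friday's flask.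

Monday's flask has no feed. There the coupling half-life with everything as charged, 0.30 min, stands against a first dimer half-life of 18.7 min, so in Monday's flask I expect coupling to outrun dimer formation. This comparison does not place Monday's flask against Sunday's flask, so I commit to no ranking.

The forecast names Monday's as best, with 96.7 % there, 89 % for Sunday's, 80.6 % for Tuesday's and 77.6 % for Friday's, which is more than my figure. Its grounds for Friday's: “starved of partner, starting material sits concentrated and dimerises”.

The simulation gives Monday's as best, with 96.7 %, then 87.8 % for Sunday's, 80.2 % for Tuesday's and 77.8 % for Friday's.

Friday's flask holds 22.1 % homo dimer at 40.0 min, against a starving loss of 24.2 %. The neighbour like Friday's with 0.038 M of starting material reckons 3.79 % by the same rule, and it shows 7.67 % homo dimer and 92.3 % target. Friday's flask is not at rest at 40.0 min. At 400 min target still reads 77.9 % and homo dimer 22.1 %, but coupling partner has fallen from 15.0 % to 0.0251 % of its charge, and second product has risen from 0.0154 M to 0.0312 M.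

The constants used here are made up; the run is a simulation.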